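The route builds ring D last by a two-bond benzannulation. Ring D is a 1,3,5-trisubstituted benzene: its hydroxyls on C3 and C5 are meta to each other and both meta to C1, the carbon that carries the trans C=C leading to ring B. Heating a 3-alkenylcyclobutenone with a siloxyacetylene forms the C3–C4 and C5–C6 bonds of ring D, closes the ring and places both oxygens in one operation. The precursor is the complete MOM-protected (S)-triarylethane in which ring B bears an (E)-2-(3-oxocyclobut-1-en-1-yl)vinyl group. The benzylic stereocentre is set earlier by chiral phosphoric acid transfer hydrogenation of an ortho-quinone methide.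

Key step: step 12

Remarks on the chemistry and assumptions:
- Ring B is taken from 5-bromo-2-hydroxy-3-methoxybenzaldehyde. Its formyl carbon becomes the stereocentre, and the bromine para to the phenol later carries the vinyl unit, so no formyl group has to be masked while the quinone methide forms.
- (Triisopropylsilyloxy)acetylene and 3-ethoxycyclobut-2-en-1-one are assumed purchasable; the siloxyalkyne is otherwise assumed available by silylation of an ynolate.
- TRIP is used as one enantiomer in step 8. Which antipode of the acid gives (S) for this substrate must be confirmed in a first small run.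
- The stereocentre is (S) throughout, with CIP order ring B > ring A > CH2 > H.
- Ar* = 3-{(1S)-2-[2,4-bis(methoxymethoxy)phenyl]-1-[3-methoxy-4-(methoxymethoxy)phenyl]ethyl}-5-methoxy-4-(methoxymethoxy)phenyl, that is, ring B numbered from the carbon bearing the two-carbon chain.

Step 1
Reactants: 1 4-bromo-2-methoxyphenol
Product: 2 4-bromo-2-methoxy-1-(methoxymethoxy)benzene
Conditions: MOMCl, i-Pr2NEt, CH2Cl2, 0 °C to rt
Reagents that add atoms: chloromethyl methyl ether, COCCl
Why: Williamson-type O-alkylation of the phenol with the reactive α-chloro ether gives the MOM ether that masks the ring A hydroxyl through the organometallic steps.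

Step 2
Reactants: 2 4-bromo-2-methoxy-1-(methoxymethoxy)benzene; 3 5-bromo-2-hydroxy-3-methoxybenzaldehyde
Product: 5 rac-4-bromo-2-{hydroxy[3-methoxy-4-(methoxymethoxy)phenyl]methyl}-6-methoxyphenol, via arylmagnesium bromide 4 (not isolated)
Conditions: Mg, I2 (cat.), THF, 40 °C (2.3 equiv of 2); then 3, THF, 0 °C to rt; aq. NH4Cl
Reagents that add atoms: none
Why: Grignard 1,2-addition to a salicylaldehyde, in which the first equivalent forms the magnesium phenoxide and the second adds to the chelated aldehyde, so the ring B phenol needs no protection and the racemic carbinol centre is erased in step 3.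

Step 3
Reactants: 5 rac-4-bromo-2-{hydroxy[3-methoxy-4-(methoxymethoxy)phenyl]methyl}-6-methoxyphenol
Product: 6 (5-bromo-2-hydroxy-3-methoxyphenyl)[3-methoxy-4-(methoxymethoxy)phenyl]methanone
Conditions: activated MnO2, CH2Cl2, rt
Reagents that add atoms: none
Why: activated MnO2 oxidises the doubly benzylic carbinol selectively to the diaryl ketone and leaves the phenol, the aryl bromide and the MOM ether alone.

Step 4
Reactants: 7 2,4-dihydroxybenzaldehyde
Product: 8 2,4-bis(methoxymethoxy)benzaldehyde
Conditions: MOMCl (3 equiv), i-Pr2NEt, CH2Cl2, 0 °C to 40 °C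
Reagents that add atoms: chloromethyl methyl ether, COCCl
Why: double O-alkylation of the phenols, driven by excess reagent and gentle warming because the hydrogen-bonded 2-hydroxyl reacts more slowly than the 4-hydroxyl.

Step 5
Reactants: 8 2,4-bis(methoxymethoxy)benzaldehyde
Product: 9 [2,4-bis(methoxymethoxy)phenyl]methanol
Conditions: NaBH4, MeOH, 0 °C
Reagents that add atoms: none
Why: borohydride reduction of the aryl aldehyde to the benzylic alcohol under conditions to which MOM ethers are inert.

Step 6
Reactants: 9 [2,4-bis(methoxymethoxy)phenyl]methanol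
Product: 10 1-(chloromethyl)-2,4-bis(methoxymethoxy)benzene
Conditions: MsCl, Et3N, LiCl, THF, 0 °C to rt; used at once
Reagents that add atoms: lithium chloride, [Li+].[Cl-]
Why: mesylation followed by chloride displacement converts the electron-rich benzylic alcohol into the chloride in a buffered, non-acidic medium that spares the MOM ethers.

Step 7
Reactants: 10 1-(chloromethyl)-2,4-bis(methoxymethoxy)benzene; 6 (5-bromo-2-hydroxy-3-methoxyphenyl)[3-methoxy-4-(methoxymethoxy)phenyl]methanone
Product: 12 rac-4-bromo-2-{2-[2,4-bis(methoxymethoxy)phenyl]-1-hydroxy-1-[3-methoxy-4-(methoxymethoxy)phenyl]ethyl}-6-methoxyphenol, via benzylmagnesium chloride 11 (not isolated)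
Conditions: Mg, THF, 0 °C, slow addition (2.5 equiv of 10); then 6, THF, 0 °C to rt; aq. NH4Cl
Reagents that add atoms: none
Why: Grignard addition of a benzylmagnesium chloride to a non-enolisable diaryl ketone held in a magnesium phenoxide chelate gives the tertiary carbinol, whose configuration is irrelevant because it ionises in step 8.

Step 8
Reactants: 12 rac-4-bromo-2-{2-[2,4-bis(methoxymethoxy)phenyl]-1-hydroxy-1-[3-methoxy-4-(methoxymethoxy)phenyl]ethyl}-6-methoxyphenol
Product: 14 4-bromo-2-{(1S)-2-[2,4-bis(methoxymethoxy)phenyl]-1-[3-methoxy-4-(methoxymethoxy)phenyl]ethyl}-6-methoxyphenol, via ortho-quinone methide 13 (not isolated)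
Conditions: 3,3'-bis(2,4,6-triisopropylphenyl)-1,1'-binaphthyl-2,2'-diyl hydrogen phosphate (10 mol%, antipode giving (S)-14), Hantzsch ester (diethyl 2,6-dimethyl-1,4-dihydropyridine-3,5-dicarboxylate, 1.5 equiv), 4 Å MS, CH2Cl2, rt
Reagents that add atoms: none
Why: organocatalytic asymmetric transfer hydrogenation, in which the chiral phosphoric acid dehydrates 12 to the ortho-quinone methide 13, hydrogen-bonds its carbonyl oxygen and binds the N–H of the Hantzsch ester through P=O, so that hydride reaches one face of the exocyclic carbon and sets the benzylic centre as (S).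

Step 9
Reactants: 14 4-bromo-2-{(1S)-2-[2,4-bis(methoxymethoxy)phenyl]-1-[3-methoxy-4-(methoxymethoxy)phenyl]ethyl}-6-methoxyphenol
Product: 15 5-bromo-1-{(1S)-2-[2,4-bis(methoxymethoxy)phenyl]-1-[3-methoxy-4-(methoxymethoxy)phenyl]ethyl}-3-methoxy-2-(methoxymethoxy)benzene
Conditions: NaH, MOMCl, THF/DMF, 0 °C to rt
Reagents that add atoms: chloromethyl methyl ether, COCCl
Why: Williamson etherification of the hindered ring B phenoxide removes the last acidic O–H before the organolithium of step 11 and the ketenes of step 12, while the diarylmethine C–H is far too weakly acidic to be touched by NaH.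

Step 10
Reactants: 15 5-bromo-1-{(1S)-2-[2,4-bis(methoxymethoxy)phenyl]-1-[3-methoxy-4-(methoxymethoxy)phenyl]ethyl}-3-methoxy-2-(methoxymethoxy)benzene
Product: 16 tributyl[(E)-2-Ar*-ethenyl]stannane
Conditions: (E)-Bu3SnCH=CHSnBu3 (3 equiv), Pd(PPh3)4 (5 mol%), toluene, 100 °C
Reagents that add atoms: (E)-1,2-bis(tributylstannyl)ethene, CCCC[Sn](CCCC)(CCCC)/C=C/[Sn](CCCC)(CCCC)CCCC
Why: Stille coupling of the aryl bromide with one terminus of the distannane, used in excess to suppress double coupling, transfers the vinyl group with retention and so fixes the (E) geometry of the later stilbene.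

Step 11
Reactants: 16 tributyl[(E)-2-Ar*-ethenyl]stannane; 17 3-ethoxycyclobut-2-en-1-one
Product: 20 3-[(E)-2-Ar*-ethenyl]cyclobut-2-en-1-one, via styryllithium 18 (not isolated), via ethoxycyclobutenol 19 (not isolated)
Conditions: n-BuLi (1.05 equiv), THF, −78 °C; 17, −78 °C; then 1 M HCl, THF, 0 °C, short
Reagents that add atoms: water, O
Why: tin–lithium exchange gives the (E)-styryllithium with retention, which adds 1,2 to the vinylogous ester 17, and brief dilute acid then hydrolyses the enol ether and eliminates the tertiary hydroxyl with carbonyl transposition (the standard preparation of 3-substituted cyclobutenones) under conditions too mild to cleave aryl MOM ethers.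

Step 12
Reactants: 20 3-[(E)-2-Ar*-ethenyl]cyclobut-2-en-1-one; 21 (triisopropylsilyloxy)acetylene
Product: 26 3-[(E)-2-Ar*-ethenyl]-5-[(triisopropylsilyl)oxy]phenol, via vinylketene 22 (not isolated), via alkenylcyclobutenone 23 (not isolated), via dienylketene 24 (not isolated), via cyclohexadienone 25 (not isolated)
Conditions: 21 (2 equiv), degassed toluene, 80 °C then 110 °C, sealed tube, dark
Reagents that add atoms: none
Why: On heating, 20 opens by conrotatory 4π cleavage of its C(=O)–CH2 bond to the vinylketene 22, whose ketene C=C adds the electron-rich alkyne 21 in a [2+2] cycloaddition to give the 4-alkenyl-3-siloxycyclobutenone 23; a second 4π opening gives the dienylketene 24, which closes to the dienone 25 and tautomerises to the phenol 26. This is the Danheiser benzannulation of a cyclobutenone with a siloxyalkyne. Ring D is closed by a thermally allowed disrotatory 6π electrocyclisation, which re-forms its C2–C3 bond after the [2+2] step has made the new C3–C4 and C5–C6 bonds. No stereocentre is created, and the benzylic (S) centre, the MOM ethers and the (E)-alkene, a spectator on the ketene β-carbon, see only heat in a neutral aprotic medium. The selectivity needed is regiochemical: the unsubstituted, nucleophilic carbon of the polarised ynol ether bonds to the ketene carbonyl carbon, so the silyloxy group ends meta to the new hydroxyl and the styryl group, fixed at C3 of the cyclobutenone, ends meta to both. An excess of 21 keeps the vinylketene from dimerising or acylating the phenol already formed.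

Step 13
Reactants: 26 3-[(E)-2-Ar*-ethenyl]-5-[(triisopropylsilyl)oxy]phenol
Product: 27 5-[(E)-2-Ar*-ethenyl]benzene-1,3-diol
Conditions: TBAF, AcOH, THF, 0 °C
Reagents that add atoms: none
Why: fluoride cleaves the aryl silyl ether through pentacoordinate silicon, with acetic acid buffering the phenoxide so that the electron-rich stilbene is not left under basic conditions.

Step 14
Reactants: 27 5-[(E)-2-Ar*-ethenyl]benzene-1,3-diol
Product: 28 5-[(E)-2-{3-[(1S)-2-(2,4-dihydroxyphenyl)-1-(4-hydroxy-3-methoxyphenyl)ethyl]-4-hydroxy-5-methoxyphenyl}ethenyl]benzene-1,3-diol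
Conditions: HCl (3 M in MeOH), 40 °C, argon, dark
Reagents that add atoms: none
Why: acid-catalysed acetal exchange with methanol removes the four MOM ethers as dimethoxymethane under conditions that the aryl methyl ethers, the diarylmethine centre and the (E)-stilbene should withstand.

Compound list
1 | 4-bromo-2-methoxyphenol | COc1cc(Br)ccc1O | starting material
2 | 4-bromo-2-methoxy-1-(methoxymethoxy)benzene | COCOc1ccc(Br)cc1OC | intermediate
3 | 5-bromo-2-hydroxy-3-methoxybenzaldehyde | COc1cc(Br)cc(C=O)c1O | starting material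
4 | [3-methoxy-4-(methoxymethoxy)phenyl]magnesium bromide (not isolated) | COCOc1ccc([Mg]Br)cc1OC | intermediate
5 | rac-4-bromo-2-{hydroxy[3-methoxy-4-(methoxymethoxy)phenyl]methyl}-6-methoxyphenol | COCOc1ccc(C(O)c2cc(Br)cc(OC)c2O)cc1OC | intermediate
6 | (5-bromo-2-hydroxy-3-methoxyphenyl)[3-methoxy-4-(methoxymethoxy)phenyl]methanone | COCOc1ccc(C(=O)c2cc(Br)cc(OC)c2O)cc1OC | intermediate
7 | 2,4-dihydroxybenzaldehyde | O=Cc1ccc(O)cc1O | starting material
8 | 2,4-bis(methoxymethoxy)benzaldehyde | COCOc1ccc(C=O)c(OCOC)c1 | intermediate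
9 | [2,4-bis(methoxymethoxy)phenyl]methanol | COCOc1ccc(CO)c(OCOC)c1 | intermediate
10 | 1-(chloromethyl)-2,4-bis(methoxymethoxy)benzene | COCOc1ccc(CCl)c(OCOC)c1 | intermediate
11 | [2,4-bis(methoxymethoxy)benzyl]magnesium chloride (not isolated) | COCOc1ccc(C[Mg]Cl)c(OCOC)c1 | intermediate
12 | rac-4-bromo-2-{2-[2,4-bis(methoxymethoxy)phenyl]-1-hydroxy-1-[3-methoxy-4-(methoxymethoxy)phenyl]ethyl}-6-methoxyphenol | COCOc1ccc(C(O)(Cc2ccc(OCOC)cc2OCOC)c2cc(Br)cc(OC)c2O)cc1OC | intermediate
13 | 4-bromo-6-{2-[2,4-bis(methoxymethoxy)phenyl]-1-[3-methoxy-4-(methoxymethoxy)phenyl]ethylidene}-2-methoxycyclohexa-2,4-dien-1-one (ortho-quinone methide, alkene geometry not fixed, not isolated) | COCOc1ccc(C(Cc2ccc(OCOC)cc2OCOC)=C2C=C(Br)C=C(OC)C2=O)cc1OC | intermediate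
14 | 4-bromo-2-{(1S)-2-[2,4-bis(methoxymethoxy)phenyl]-1-[3-methoxy-4-(methoxymethoxy)phenyl]ethyl}-6-methoxyphenol | COc1cc([C@H](Cc2ccc(OCOC)cc2OCOC)c2cc(Br)cc(OC)c2O)ccc1OCOC | intermediate
15 | 5-bromo-1-{(1S)-2-[2,4-bis(methoxymethoxy)phenyl]-1-[3-methoxy-4-(methoxymethoxy)phenyl]ethyl}-3-methoxy-2-(methoxymethoxy)benzene | COc1cc([C@H](Cc2ccc(OCOC)cc2OCOC)c2cc(Br)cc(OC)c2OCOC)ccc1OCOC | intermediate
16 | tributyl[(E)-2-Ar*-ethenyl]stannane | COc1cc([C@H](Cc2ccc(OCOC)cc2OCOC)c2cc(/C=C/[Sn](CCCC)(CCCC)CCCC)cc(OC)c2OCOC)ccc1OCOC | intermediate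
17 | 3-ethoxycyclobut-2-en-1-one | CCOC1=CC(=O)C1 | starting material
18 | [(E)-2-Ar*-ethenyl]lithium (not isolated) | COc1cc([C@H](Cc2ccc(OCOC)cc2OCOC)c2cc(/C=C/[Li])cc(OC)c2OCOC)ccc1OCOC | intermediate
19 | 3-ethoxy-1-[(E)-2-Ar*-ethenyl]cyclobut-2-en-1-ol (lithium alkoxide in the flask, drawn as the alcohol; carbinol centre not controlled, not isolated) | COc1cc([C@H](Cc2ccc(OCOC)cc2OCOC)c2cc(/C=C/C3(O)C=C(OCC)C3)cc(OC)c2OCOC)ccc1OCOC | intermediate
20 | 3-[(E)-2-Ar*-ethenyl]cyclobut-2-en-1-one | COc1cc([C@H](Cc2ccc(OCOC)cc2OCOC)c2cc(/C=C/C3=CC(=O)C3)cc(OC)c2OCOC)ccc1OCOC | intermediate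
21 | (triisopropylsilyloxy)acetylene [(ethynyloxy)tri(propan-2-yl)silane] | C#CO[Si](C(C)C)(C(C)C)C(C)C | starting material
22 | (4E)-3-methylidene-5-Ar*-penta-1,4-dien-1-one (vinylketene, not isolated) | COc1cc([C@H](Cc2ccc(OCOC)cc2OCOC)c2cc(/C=C/C(=C)C=C=O)cc(OC)c2OCOC)ccc1OCOC | intermediate
23 | 4-[(3E)-4-Ar*-buta-1,3-dien-2-yl]-3-[(triisopropylsilyl)oxy]cyclobut-2-en-1-one (ring CH centre not controlled, not isolated) | COc1cc([C@H](Cc2ccc(OCOC)cc2OCOC)c2cc(/C=C/C(=C)C3C(O[Si](C(C)C)(C(C)C)C(C)C)=CC3=O)cc(OC)c2OCOC)ccc1OCOC | intermediate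
24 | (3E,6E)-5-methylidene-7-Ar*-3-[(triisopropylsilyl)oxy]hepta-1,3,6-trien-1-one (dienylketene, ketene and CH2=C cis across C3=C4, not isolated) | COc1cc([C@H](Cc2ccc(OCOC)cc2OCOC)c2cc(/C=C/C(=C)/C=C(\C=C=O)O[Si](C(C)C)(C(C)C)C(C)C)cc(OC)c2OCOC)ccc1OCOC | intermediate
25 | 5-[(E)-2-Ar*-ethenyl]-3-[(triisopropylsilyl)oxy]cyclohexa-2,4-dien-1-one (not isolated) | COc1cc([C@H](Cc2ccc(OCOC)cc2OCOC)c2cc(/C=C/C3=CC(O[Si](C(C)C)(C(C)C)C(C)C)=CC(=O)C3)cc(OC)c2OCOC)ccc1OCOC | intermediate
26 | 3-[(E)-2-Ar*-ethenyl]-5-[(triisopropylsilyl)oxy]phenol | COc1cc([C@H](Cc2ccc(OCOC)cc2OCOC)c2cc(/C=C/c3cc(O)cc(O[Si](C(C)C)(C(C)C)C(C)C)c3)cc(OC)c2OCOC)ccc1OCOC | intermediate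
27 | 5-[(E)-2-Ar*-ethenyl]benzene-1,3-diol | COc1cc([C@H](Cc2ccc(OCOC)cc2OCOC)c2cc(/C=C/c3cc(O)cc(O)c3)cc(OC)c2OCOC)ccc1OCOC | intermediate
28 | 5-[(E)-2-{3-[(1S)-2-(2,4-dihydroxyphenyl)-1-(4-hydroxy-3-methoxyphenyl)ethyl]-4-hydroxy-5-methoxyphenyl}ethenyl]benzene-1,3-diol | COc1cc([C@H](Cc2ccc(O)cc2O)c2cc(/C=C/c3cc(O)cc(O)c3)cc(OC)c2O)ccc1O | target

Total step count: 14. Longest linear sequence: 11 steps (steps 1, 2, 3 and 7 to 14; the ring C branch, steps 4 to 6, joins at step 7 and is equally long).

Steps most likely to fail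

Step 12. The vinylketene may be consumed by dimerisation or by acylating the phenol already formed instead of being captured by the alkyne, or the cascade may stall before the second ring opening. The fallback sets out from 16 and gives up the benzannulation for a cross-coupling that brings ring D in ready-made. Stille coupling of 16 with 1-bromo-3,5-bis(methoxymethoxy)benzene F1 (from 5-bromobenzene-1,3-diol, MOMCl and i-Pr2NEt) under Pd(PPh3)4 in toluene at 100 °C should give the hexa-MOM ether of the target F2 with the (E)-alkene retained. Methanolic HCl as in step 14 then removes all six MOM groups, and the route is rejoined at 28.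

Step 8. Facial discrimination in the hydride transfer may be poor, because the quinone methide carbon carries an aryl and a benzyl group of similar size and its geometry is not fixed. A racemic background path through protonation of the dehydrated triarylethene at the wrong carbon may also erode the selectivity. The fallback sets out from 12 and replaces asymmetric catalysis by resolution. The same dehydrative transfer hydrogenation, run with achiral diphenyl phosphate and Hantzsch ester, should give the racemic phenol F3. This is resolved by preparative supercritical-fluid chromatography on a chiral stationary phase (amylose tris(3,5-dimethylphenylcarbamate)). The (S)-enantiomer is 14, where the route is rejoined, and the (R)-enantiomer F4 is set aside.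

Step 11. The alkyllithium may deprotonate the polyether during tin–lithium exchange, either ortho to the MOM-oxy groups of ring C or at the diarylmethine C–H, which would erode the configuration. MOM groups may also be lost during the acidic enol ether hydrolysis. The fallback sets out from 15 and builds the cyclobutenone on a small fragment. Mono tin–lithium exchange of (E)-1,2-bis(tributylstannyl)ethene (n-BuLi, THF, −78 °C) gives (E)-2-(tributylstannyl)ethenyllithium F5. This adds to 17 to give 3-ethoxy-1-[(E)-2-(tributylstannyl)ethenyl]cyclobut-2-en-1-ol F6. Brief treatment with oxalic acid on wet silica gives 3-[(E)-2-(tributylstannyl)ethenyl]cyclobut-2-en-1-one F7. Stille coupling of F7 with 15 (Pd2(dba)3, P(t-Bu)3, CsF, dioxane, 40 °C) then gives 20, where the route is rejoined, so that the chiral polyether meets neither an alkyllithium nor aqueous acid.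

Further compounds
F1 | step 12 | 1-bromo-3,5-bis(methoxymethoxy)benzene | COCOc1cc(Br)cc(OCOC)c1
F2 | step 12 | 1-[(E)-2-Ar*-ethenyl]-3,5-bis(methoxymethoxy)benzene (hexa-MOM ether of the target) | COc1cc([C@H](Cc2ccc(OCOC)cc2OCOC)c2cc(/C=C/c3cc(OCOC)cc(OCOC)c3)cc(OC)c2OCOC)ccc1OCOC
F3 | step 8 | rac-4-bromo-2-{2-[2,4-bis(methoxymethoxy)phenyl]-1-[3-methoxy-4-(methoxymethoxy)phenyl]ethyl}-6-methoxyphenol | COc1cc(C(Cc2ccc(OCOC)cc2OCOC)c2cc(Br)cc(OC)c2O)ccc1OCOC
F4 | step 8 | 4-bromo-2-{(1R)-2-[2,4-bis(methoxymethoxy)phenyl]-1-[3-methoxy-4-(methoxymethoxy)phenyl]ethyl}-6-methoxyphenol | COc1cc([C@@H](Cc2ccc(OCOC)cc2OCOC)c2cc(Br)cc(OC)c2O)ccc1OCOC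
F5 | step 11 | (E)-2-(tributylstannyl)ethenyllithium | CCCC[Sn](CCCC)(CCCC)/C=C/[Li]
F6 | step 11 | 3-ethoxy-1-[(E)-2-(tributylstannyl)ethenyl]cyclobut-2-en-1-ol | CCOC1=CC(O)(/C=C/[Sn](CCCC)(CCCC)CCCC)C1
F7 | step 11 | 3-[(E)-2-(tributylstannyl)ethenyl]cyclobut-2-en-1-one | CCCC[Sn](CCCC)(CCCC)/C=C/C1=CC(=O)C1
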